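The readings stem from a simulated flask on assumed constants; the scatter is artificial.

The slowness struck me first when you asked for a quick number: at 15.0 h, teal and grey together still held a mean 67.3% of their electrophile.

| flask | electrophile | nucleophile | free base | remark | time |
|---|---|---|---|---|---|
| teal | 0.30 M | 1.3 equiv | 0.75 equiv | run made earlier |  |
| grey | 0.30 M | 1.3 equiv | 1.5 equiv | run made earlier |  |
| north-east | 0.30 M | 1.30 equiv | 2.20 equiv |  | 20 h |
| east | 0.30 M | 1.30 equiv | 1.10 equiv |  | 20 h |

| run | time / h | electrophile / % | target / % |
|---|---|---|---|
| teal | 1.00 | 94.6 | 3.2 |
| teal | 2.50 | 93.6 | 6.1 |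
| teal | 6.00 | 83.2 | 12.1 |
| teal | 15.0 | 66.4 | 24.7 |
| grey | 1.00 | 97.5 | 2.1 |
| grey | 2.50 | 93.6 | 7.2 |
| grey | 6.00 | 81.0 | 14.0 |
| grey | 15.0 | 68.2 | 24.3 |

(each reading ± 1 percentage point)

- part of the electrophile that has reacted at the end, north-east
- part of the electrophile that has reacted at the end, east
- what raising the equivalents of free base from its lowest to its highest value here does to the part of the electrophile that has reacted (changes below 5 percentage points count as none) (no change / it rises / it falls)



Your hunch was that more free base would hurry the flask along. But grey carried twice the free base of teal, and at 15.0 h it held 68.2% of its electrophile against 66.4% in teal, a gap of 1.8 percentage points on readings scattered by 1 point each. So I left free base out of my reckoning.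

I treated the electrophile, the limiting reagent, as pseudo-first-order with c(nucleophile) held at its mean, counting one nucleophile lost per electrophile. From 0.390 M at the start, that mean was 0.341 M over those hours. This gave, as a reading that carries their scatter, k = 0.0774 L mol⁻¹ h⁻¹, the logarithm of charged over remaining electrophile, divided by the time and by mean c(nucleophile).

The mean depends on the answer, so the answer had to go round. For north-east and east at 20 h, c(nucleophile) as charged gave 45.3% reacted. That lowered the mean to 0.322 M, which gave 39.3%. That raised the mean to 0.331 M, which gave 40.1%. I committed to that figure for both flasks.

The forecast stood slightly higher, at 41% for north-east and 41% for east with no change, on the words “The rate therefore looks zero order in free base”.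

North-east gave 41.9% and east 40.9%, a change of 0.94 points from lowest to highest free base, which counts as no change. The part reacted in east was not its yield of target, though: at 20.0 h east held 29.6% of target and 11.4% of isomer of the product, a passing that makes no difference there to the part reacted. Going round once more with 40.9% in the mean, k returned 39.9% for east.

    electrophile + nucleophile → acid set free + target (k = 2.50 × 10⁻⁵ L mol⁻¹ s⁻¹)
    nucleophile + acid set free ⇌ protonated nucleophile, settled at all times (K = 3400 L mol⁻¹)
    acid set free + free base ⇌ salt of the base, settled at all times (K = 6300 L mol⁻¹)
    target ⇌ isomer of the product (K = 0.390, k = 2.30 × 10⁻⁴ s⁻¹)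
    electrophile + acid set free → side product (k = 3.90 × 10⁻⁵ L mol⁻¹ s⁻¹)

For a further flask, like north-east but with 0.51 M of electrophile, I went round in the same way: from 0.663 M of nucleophile, k gave 64.2%, then 53.9%, then 55.7%. The computed flask gave 55.7%.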